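Its constants were chosen freely.

The pitfall in this flask is to divide free monomer by the initiator charged, as if every initiator began a chain at once, which gives 16.7.

    free monomer + initiator → living end + monomer in chains (k1 = 0.295 L mol⁻¹ min⁻¹)
    free monomer + living end → monomer in chains + living end, rate k2*[living end]*[free monomer] (k2 = 65.3 L mol⁻¹ min⁻¹)
    protic impurity + free monomer → quenched substrate (k3 = 3.24 L mol⁻¹ min⁻¹)

free monomer 0.40 M; protic impurity 0.0800 M; initiator 24 mM; time 2.5 min

- whether the average number of monomer units in a chain (chains begun, living or dead) reaches 10 by 2.5 min (yes / no)
- average number of monomer units in a chain (chains begun, living or dead) at 2.5 min

- the average divides the monomer in chains by the number of chains begun, living and dead together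
- run time (flask): 2.5 min

Why is that division wrong here? Because initiation is slow: with free monomer at its charge, the initiator's half-life is 5.87 min, longer than the run. Propagation also stands 2.35 powers of ten above initiation in its constant. In this flask, chains are still being begun while older ones grow.

What measures length, then? Let f be the fraction of the free monomer charge still free, and let the exposure τ be the time integral of f. While the initiator stays near its charge, chains begun rise in step with τ, and the mean chain has seen half of the exposure. So length = one + gτ, where the length gain 13.1 min⁻¹ is half of k2 times the monomer charge. The initiator charge cancels in this reckoning.

Doesn't the protic impurity break chains? Not in this scheme: it takes free monomer, so it acts through f.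

What is your number? I try a mean f of 0.7, so τ is 1.75 min. Then quenched substrate takes 17.9% of the monomer charge and chains take 29.6%, leaving 52.5% of that charge free at the end. Averaging the two ends gives τ = 1.91 min, so the length is 26.0. Length 10 needs 0.689 min of exposure, less than τ, so my answer is yes.

Where is this weakest? That τ spends 20.1% of the initiator, so the straight line is rough by the end.

The forecast says yes and 26, within 23 to 29, on the ground that “each of those few chains has grown long”.

The flask gives yes and a length of 26.1 at 2.5 min. It passes length 10 at 0.744 min, when 16.3% of the free monomer has reacted. Over that stretch the mean f, taken between the two ends, is 0.918, so the exposure is 0.683 min, and with the length gain 13.1 min⁻¹ this gives a length of 9.95.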